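**Plan**

- Labels: ring A is the trimethoxyarene C1–C6; ring B is the seven-membered ring C1, C2, C1', C7', C8', C8, C7; ring C is the dienone C1'–C6' with C4'=O. The enabling feature is C7, a secondary benzylic carbinol bonded to C1 of ring A and to C8(H)Me, so ring B can be closed at C1–C7 by adding a C1 aryl–metal to a C7 aldehyde.
- Retrosynthetic cuts, in order: C1–C7 (aryl boronate onto aldehyde, rhodium); C1–B back to the C1 phenol oxygen through its triflate; C4'=O back to C4'H2 of a bis-enol ether diene; C1'–C7' (Birch reductive alkylation); C2–C1' (Suzuki–Miyaura).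
- Forward: the biaryl bond comes first; ring C is then dearomatised and the four-carbon chain joined at C1'; ring C is oxidised to the dienone; oxygen at C1 is exchanged for boron; the C7 aldehyde is unmasked; ring B is closed last, and this closure gives the target itself.
- Stereochemistry: C8 and C8' come from (2S,3S)-2,3-dimethylsuccinic acid and pass through no enolisable stage before the final aldehyde. C7 is set in the ring closure by the neighbouring C8 centre and a chiral diene on rhodium. C1' carries two identical ring C arms and is not stereogenic.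
- Ring C is taken to the dienone before the closure so that the chromium/peroxide oxidation meets neither boron nor a benzylic carbinol, and C7 needs no protecting group.

Key step: step 12

Assumption: the (R,R) enantiomer of the diene ligand in step 12 is taken as the one matched to the substrate's own facial preference; this rests on a model, and the mirror-image ligand would be used in the same way if the pairing proved mismatched.

**Route**

Step 1
Reactants: 1 3,4,5-trimethoxyphenol
Product: 2 2-bromo-3,4,5-trimethoxyphenol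
Conditions: NBS (1.0 equiv), CH2Cl2, −78 °C to 0 °C
Reagents that add atoms: N-bromosuccinimide, O=C1CCC(=O)N1Br
Why: Electrophilic aromatic bromination in which the hydroxyl group directs NBS to its ortho carbon C2 (both ortho positions are equivalent), one equivalent at low temperature limiting a second bromination and oxidation of the electron-rich ring.

Step 2
Reactants: 2 2-bromo-3,4,5-trimethoxyphenol; 3 3,5-dimethoxyphenylboronic acid
Product: 4 2-(3,5-dimethoxyphenyl)-3,4,5-trimethoxyphenol
Conditions: Pd(OAc)2 (3 mol%), SPhos (6 mol%), K3PO4 (3 equiv), toluene/H2O (10:1), 90 °C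
Reagents that add atoms: none
Why: Suzuki–Miyaura coupling in which the bulky, electron-rich SPhos ligand lets zerovalent palladium insert into the di-ortho-substituted C2–Br bond and lets the hindered biaryl eliminate, while the unhindered boronic acid transmetalates readily and the free phenol is carried as its phenoxide.

Step 3
Reactants: 5 (2S,3S)-2,3-dimethylsuccinic acid
Product: 6 (2S,3S)-2,3-dimethylbutane-1,4-diol
Conditions: LiAlH4 (3 equiv), THF, 0 °C to reflux; aqueous work-up
Reagents that add atoms: none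
Why: Hydride reduction of both carboxyl groups with LiAlH4 runs through carboxylate and aluminate stages that do not enolise, so the two methyl-bearing centres pass unchanged into the C2-symmetric diol.

Step 4
Reactants: 6 (2S,3S)-2,3-dimethylbutane-1,4-diol
Product: 8 (2S,3S)-4-(tert-butyldimethylsilyloxy)-2,3-dimethylbutan-1-ol, via sodium monoalkoxide 7 (not isolated)
Conditions: NaH (1.0 equiv), THF, 0 °C to rt; then TBSCl (1.0 equiv), rt
Reagents that add atoms: tert-butyldimethylsilyl chloride, CC(C)(C)[Si](C)(C)Cl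
Why: Monosilylation of a symmetrical diol through its poorly soluble monosodium alkoxide (Williamson-type O-silylation), which reacts once with TBSCl; the diol is C2-symmetric, so both hydroxyls are equivalent and one product results.

Step 5
Reactants: 8 (2S,3S)-4-(tert-butyldimethylsilyloxy)-2,3-dimethylbutan-1-ol
Product: 9 tert-butyl[(2S,3S)-4-iodo-2,3-dimethylbutoxy]dimethylsilane
Conditions: PPh3 (1.2 equiv), iodine (1.2 equiv), imidazole (2.5 equiv), CH2Cl2, 0 °C to rt
Reagents that add atoms: iodine, [I][I]
Why: Appel-type iodination in which the primary alkoxyphosphonium ion is displaced by iodide in an SN2 reaction at CH2 that touches neither stereocentre nor the silyl ether.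

Step 6
Reactants: 4 2-(3,5-dimethoxyphenyl)-3,4,5-trimethoxyphenol; 9 tert-butyl[(2S,3S)-4-iodo-2,3-dimethylbutoxy]dimethylsilane
Product: 12 2-[1-[(2R,3S)-4-(tert-butyldimethylsilyloxy)-2,3-dimethylbutyl]-3,5-dimethoxycyclohexa-2,5-dien-1-yl]-3,4,5-trimethoxyphenol, via lithium phenoxide 10 (not isolated), via dilithium cyclohexadienyl anion 11 (not isolated)
Conditions: n-BuLi (1.05 equiv), THF, −78 °C; Li (2.5 equiv), NH3(l)/THF, −78 °C; then 9 (1.5 equiv), −78 °C to −40 °C; solid NH4Cl, NH3 evaporated; chromatography on Et3N-treated silica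
Reagents that add atoms: none
Why: Birch reductive alkylation of a 3,5-dimethoxybiaryl, in which lithium in ammonia transfers two electrons to ring C, ammonia protonates C4' between the methoxy groups, and the remaining aryl-substituted cyclohexadienyl anion is alkylated at its central carbon C1' by the primary iodide (SN2, no change at C8 or C8'), while ring A is shielded from reduction as its phenoxide, which is also a far weaker nucleophile than the carbanion.

Step 7
Reactants: 12 2-[1-[(2R,3S)-4-(tert-butyldimethylsilyloxy)-2,3-dimethylbutyl]-3,5-dimethoxycyclohexa-2,5-dien-1-yl]-3,4,5-trimethoxyphenol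
Product: 13 2-[1-[(2R,3S)-4-(tert-butyldimethylsilyloxy)-2,3-dimethylbutyl]-3,5-dimethoxycyclohexa-2,5-dien-1-yl]-3,4,5-trimethoxyphenyl trifluoromethanesulfonate
Conditions: PhNTf2 (1.3 equiv), Et3N (3 equiv), DMAP (10 mol%), CH2Cl2, 0 °C to rt
Reagents that add atoms: N-phenylbis(trifluoromethanesulfonimide), O=S(=O)(N(c1ccccc1)S(=O)(=O)C(F)(F)F)C(F)(F)F
Why: Aryl triflate formation by O-sulfonylation of the phenol with PhNTf2 and amine base, kept basic throughout so that the acid-labile bis-enol ether and the silyl ether survive and the phenol can no longer add to a neighbouring enol ether.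

Step 8
Reactants: 13 2-[1-[(2R,3S)-4-(tert-butyldimethylsilyloxy)-2,3-dimethylbutyl]-3,5-dimethoxycyclohexa-2,5-dien-1-yl]-3,4,5-trimethoxyphenyl trifluoromethanesulfonate
Product: 14 2-[1-[(2R,3S)-4-(tert-butyldimethylsilyloxy)-2,3-dimethylbutyl]-3,5-dimethoxy-4-oxocyclohexa-2,5-dien-1-yl]-3,4,5-trimethoxyphenyl trifluoromethanesulfonate
Conditions: (C5H5NH)2Cr2O7 (pyridinium dichromate, 3 equiv, chromium mediator), t-BuOOH (anhydrous in decane, 4 equiv, terminal oxidant), Celite, benzene, 10 °C to rt
Reagents that add atoms: tert-butyl hydroperoxide, CC(C)(C)OO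
Why: Bis-allylic oxidation of a 3,3-disubstituted cyclohexa-1,4-diene to the cross-conjugated cyclohexa-2,5-dienone with chromium/tert-butyl hydroperoxide, in which C4'H2 is the only doubly allylic position because C1' is quaternary, hydrogen abstraction there gives a pentadienyl radical that is oxygenated at its central carbon, and the triflate, silyl ether and arene carry no comparably weak C–H bond.

Step 9
Reactants: 14 2-[1-[(2R,3S)-4-(tert-butyldimethylsilyloxy)-2,3-dimethylbutyl]-3,5-dimethoxy-4-oxocyclohexa-2,5-dien-1-yl]-3,4,5-trimethoxyphenyl trifluoromethanesulfonate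
Product: 15 4-[(2R,3S)-4-(tert-butyldimethylsilyloxy)-2,3-dimethylbutyl]-2,6-dimethoxy-4-[2,3,4-trimethoxy-6-(4,4,5,5-tetramethyl-1,3,2-dioxaborolan-2-yl)phenyl]cyclohexa-2,5-dien-1-one
Conditions: B2pin2 (1.5 equiv), Pd2(dba)3 (2.5 mol%), XPhos (10 mol%), KOAc (3 equiv), 1,4-dioxane, 90 °C
Reagents that add atoms: bis(pinacolato)diboron, CC1(C)OB(OC1(C)C)B1OC(C)(C)C(C)(C)O1
Why: Miyaura borylation of the aryl triflate, in which XPhos enables oxidative addition of zerovalent palladium next to the quaternary C1', KOAc mediates boron transfer from B2pin2, and the dienone and silyl ether are inert to the weakly basic conditions.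

Step 10
Reactants: 15 4-[(2R,3S)-4-(tert-butyldimethylsilyloxy)-2,3-dimethylbutyl]-2,6-dimethoxy-4-[2,3,4-trimethoxy-6-(4,4,5,5-tetramethyl-1,3,2-dioxaborolan-2-yl)phenyl]cyclohexa-2,5-dien-1-one
Product: 16 4-[(2R,3S)-4-hydroxy-2,3-dimethylbutyl]-2,6-dimethoxy-4-[2,3,4-trimethoxy-6-(4,4,5,5-tetramethyl-1,3,2-dioxaborolan-2-yl)phenyl]cyclohexa-2,5-dien-1-one
Conditions: (1S)-camphor-10-sulfonic acid (10 mol%), MeOH/CH2Cl2 (1:1), 0 °C
Reagents that add atoms: none
Why: Acid-catalysed methanolysis of the primary silyl ether; ring C is now a dienone, so no acid-labile enol ether remains, and the pinacol boronate tolerates catalytic sulfonic acid in methanol at 0 °C.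

Step 11
Reactants: 16 4-[(2R,3S)-4-hydroxy-2,3-dimethylbutyl]-2,6-dimethoxy-4-[2,3,4-trimethoxy-6-(4,4,5,5-tetramethyl-1,3,2-dioxaborolan-2-yl)phenyl]cyclohexa-2,5-dien-1-one
Product: 17 (2S,3R)-4-[3,5-dimethoxy-4-oxo-1-[2,3,4-trimethoxy-6-(4,4,5,5-tetramethyl-1,3,2-dioxaborolan-2-yl)phenyl]cyclohexa-2,5-dien-1-yl]-2,3-dimethylbutanal
Conditions: Dess–Martin periodinane (1.3 equiv), CH2Cl2, 0 °C to rt
Reagents that add atoms: none
Why: Dess–Martin oxidation of the primary alcohol to the aldehyde under mild, non-basic conditions that neither epimerise the α-centre C8 nor oxidise the aryl boronate, the aldehyde being used at once.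

Step 12
Reactants: 17 (2S,3R)-4-[3,5-dimethoxy-4-oxo-1-[2,3,4-trimethoxy-6-(4,4,5,5-tetramethyl-1,3,2-dioxaborolan-2-yl)phenyl]cyclohexa-2,5-dien-1-yl]-2,3-dimethylbutanal
Product: 18 (7R,8S,9R)-9-hydroxy-2,3,3',4,5'-pentamethoxy-7,8-dimethyl-6,7,8,9-tetrahydrospiro[benzo[7]annulene-5,1'-cyclohexa[2,5]dien]-4'-one, the target (7R,8S,8'R in the labels used here)
Conditions: [RhCl(C2H4)2]2 (3 mol%), (R,R)-Ph-bod* [(1R,4R)-2,5-diphenylbicyclo[2.2.2]octa-2,5-diene] (7 mol%), K3PO4 (0.2 equiv), 1,4-dioxane/H2O (10:1), 0.01 M, 40 °C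
Reagents that add atoms: none
Why: Aqueous base converts the chloride precatalyst into a monovalent rhodium hydroxide bearing the chiral diene, which transmetalates with the C1 pinacol boronate; the C1 aryl–rhodium binds the tethered aldehyde, inserts its C7=O bond (1,2-addition), and water cleaves the rhodium alkoxide to release the carbinol and return the hydroxide. The closest known reaction type is the rhodium-catalysed intramolecular 1,2-addition of aryl boronates to aldehydes and ketones giving cyclic benzylic alcohols, mostly five- and six-membered. Ring B closes in a 7-exo-trig mode, helped by the ortho relationship of C1 to the quaternary C1' and by the three substituted carbons of the tether, which hold the aldehyde near the metal. The new centre C7 is controlled by the adjacent C8 centre: in a chair-like seven-membered transition structure with both methyl groups pseudo-equatorial, the rhodium-bound oxygen lies pseudo-equatorial, anti to C8' and trans to the C8 methyl, which corresponds to 7R, and the chiral diene is chosen to favour the same aldehyde face. The step needs chemoselectivity for the aldehyde over the dienone and over protodeboronation, and retention at C8: the dienone β-carbons could be reached only through a four-membered ring and are shielded by C1' and the α-methoxy groups, the dienone carbonyl is out of reach, high dilution suppresses intermolecular conjugate addition, and the weakly basic, low-temperature medium leaves the α-centre of the aldehyde untouched.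

**Compound list**

1 | 3,4,5-trimethoxyphenol | COc1cc(O)cc(OC)c1OC | starting material
2 | 2-bromo-3,4,5-trimethoxyphenol | COc1cc(O)c(Br)c(OC)c1OC | intermediate
3 | 3,5-dimethoxyphenylboronic acid | COc1cc(cc(OC)c1)B(O)O | starting material
4 | 2-(3,5-dimethoxyphenyl)-3,4,5-trimethoxyphenol | COc1cc(OC)cc(c1)-c1c(O)cc(OC)c(OC)c1OC | intermediate
5 | (2S,3S)-2,3-dimethylsuccinic acid | OC(=O)[C@@H](C)[C@H](C)C(O)=O | starting material
6 | (2S,3S)-2,3-dimethylbutane-1,4-diol | OC[C@@H](C)[C@H](C)CO | intermediate
7 | sodium (2S,3S)-4-hydroxy-2,3-dimethylbutan-1-olate (not isolated) | [Na+].[O-]C[C@@H](C)[C@H](C)CO | intermediate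
8 | (2S,3S)-4-(tert-butyldimethylsilyloxy)-2,3-dimethylbutan-1-ol | OC[C@@H](C)[C@H](C)CO[Si](C)(C)C(C)(C)C | intermediate
9 | tert-butyl[(2S,3S)-4-iodo-2,3-dimethylbutoxy]dimethylsilane | IC[C@@H](C)[C@H](C)CO[Si](C)(C)C(C)(C)C | intermediate
10 | lithium 2-(3,5-dimethoxyphenyl)-3,4,5-trimethoxyphenoxide (not isolated) | [Li+].[O-]c1cc(OC)c(OC)c(OC)c1-c1cc(OC)cc(OC)c1 | intermediate
11 | dilithium salt of the phenoxide and the 3,5-dimethoxycyclohexa-2,5-dien-1-yl anion at C1' (not isolated) | [Li+].[Li+].[O-]c1cc(OC)c(OC)c(OC)c1[C-]1C=C(OC)CC(OC)=C1 | intermediate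
12 | 2-[1-[(2R,3S)-4-(tert-butyldimethylsilyloxy)-2,3-dimethylbutyl]-3,5-dimethoxycyclohexa-2,5-dien-1-yl]-3,4,5-trimethoxyphenol | COC1=CC(C=C(OC)C1)(C[C@@H](C)[C@H](C)CO[Si](C)(C)C(C)(C)C)c1c(O)cc(OC)c(OC)c1OC | intermediate
13 | aryl triflate of 12 | COC1=CC(C=C(OC)C1)(C[C@@H](C)[C@H](C)CO[Si](C)(C)C(C)(C)C)c1c(OS(=O)(=O)C(F)(F)F)cc(OC)c(OC)c1OC | intermediate
14 | 2-[1-[(2R,3S)-4-(tert-butyldimethylsilyloxy)-2,3-dimethylbutyl]-3,5-dimethoxy-4-oxocyclohexa-2,5-dien-1-yl]-3,4,5-trimethoxyphenyl trifluoromethanesulfonate | COC1=CC(C=C(OC)C1=O)(C[C@@H](C)[C@H](C)CO[Si](C)(C)C(C)(C)C)c1c(OS(=O)(=O)C(F)(F)F)cc(OC)c(OC)c1OC | intermediate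
15 | 4-[(2R,3S)-4-(tert-butyldimethylsilyloxy)-2,3-dimethylbutyl]-2,6-dimethoxy-4-[2,3,4-trimethoxy-6-(pinacolboryl)phenyl]cyclohexa-2,5-dien-1-one | COC1=CC(C=C(OC)C1=O)(C[C@@H](C)[C@H](C)CO[Si](C)(C)C(C)(C)C)c1c(cc(OC)c(OC)c1OC)B1OC(C)(C)C(C)(C)O1 | intermediate
16 | 4-[(2R,3S)-4-hydroxy-2,3-dimethylbutyl]-2,6-dimethoxy-4-[2,3,4-trimethoxy-6-(pinacolboryl)phenyl]cyclohexa-2,5-dien-1-one | COC1=CC(C=C(OC)C1=O)(C[C@@H](C)[C@H](C)CO)c1c(cc(OC)c(OC)c1OC)B1OC(C)(C)C(C)(C)O1 | intermediate
17 | (2S,3R)-4-[3,5-dimethoxy-4-oxo-1-[2,3,4-trimethoxy-6-(pinacolboryl)phenyl]cyclohexa-2,5-dien-1-yl]-2,3-dimethylbutanal | COC1=CC(C=C(OC)C1=O)(C[C@@H](C)[C@H](C)C=O)c1c(cc(OC)c(OC)c1OC)B1OC(C)(C)C(C)(C)O1 | intermediate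
18 | (7R,8S,9R)-9-hydroxy-2,3,3',4,5'-pentamethoxy-7,8-dimethyl-6,7,8,9-tetrahydrospiro[benzo[7]annulene-5,1'-cyclohexa[2,5]dien]-4'-one | COC1=CC2(C=C(OC)C1=O)C[C@@H](C)[C@H](C)[C@@H](O)c1cc(OC)c(OC)c(OC)c12 | target

**Totals and risks**

Total step count: 12.
Longest linear sequence: 10 steps, from 5 to 18 (steps 3, 4, 5, 6, 7, 8, 9, 10, 11, 12).

Steps most likely to fail:

1. Ring closure, step 12. The aryl–rhodium may add to the wrong face of the aldehyde, because the preference of the C8 centre in a seven-membered transition structure is not secure and the ligand may not override it. The fallback still sets out from 17 with the same closure. If this gives mainly the C7 epimer, the (7S,8S,8'R)-alcohol F1, that alcohol is inverted under Mitsunobu conditions (4-nitrobenzoic acid, PPh3, DIAD, THF, 0 °C) to the (7R)-4-nitrobenzoate F2. K2CO3 in MeOH then cleaves the ester, and the route is rejoined at 18. C7 is then set by SN2 displacement and no longer by carbonyl addition.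

2. Dienone formation, step 8. Chromium species or peroxyl radicals may attack the electron-rich enol ether double bonds (cleavage or oxygenation at carbon) instead of abstracting hydrogen from C4'H2. The fallback sets out from 13 and reaches the same oxidation level through a tricarbonyl. Mild hydrolysis (oxalic acid, THF/H2O, rt) gives the 5,5-disubstituted cyclohexane-1,3-dione F3. Regitz diazo transfer (TsN3, Et3N, MeCN) gives the 2-diazo-1,3-dione F4. Oxygen transfer from dimethyldioxirane (acetone, 0 °C) gives the 1,2,3-trione, expected as its bis-enol tautomer, the 2,6-dihydroxydienone F5; aromatisation is blocked by the quaternary C1'. Double O-methylation (MeI, K2CO3, acetone) then gives 14, where the route is rejoined.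

3. Borylation, step 9. Oxidative addition of zerovalent palladium into the C1–O bond beside the quaternary C1' may be too slow, so that reduction or hydrolysis of the triflate takes over. The fallback sets out from 14 and uses the triflate itself as the aryl donor for the same C1–C7 bond. Methanolysis of the silyl ether (camphorsulfonic acid, MeOH/CH2Cl2, 0 °C) gives the alcohol triflate F6. Dess–Martin oxidation gives the aldehyde triflate F7. A Nozaki–Hiyama–Kishi closure (CrCl2, 4 equiv, NiCl2, 5 mol%, DMF, rt, high dilution) then forms ring B, and the route is rejoined at 18. A C7 epimer from this closure would be corrected as described for the ring closure above.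

Further compounds
F1 | step 12 | (7S,8S,8'R)-alcohol, the C7 epimer of 18 | COC1=CC2(C=C(OC)C1=O)C[C@@H](C)[C@H](C)[C@H](O)c1cc(OC)c(OC)c(OC)c12
F2 | step 12 | (7R)-4-nitrobenzoate of 18 | COC1=CC2(C=C(OC)C1=O)C[C@@H](C)[C@H](C)[C@@H](OC(=O)c3ccc(cc3)[N+](=O)[O-])c1cc(OC)c(OC)c(OC)c12
F3 | step 8 | 2-[1-[(2R,3S)-4-(tert-butyldimethylsilyloxy)-2,3-dimethylbutyl]-3,5-dioxocyclohexyl]-3,4,5-trimethoxyphenyl trifluoromethanesulfonate | O=C1CC(=O)CC(C1)(C[C@@H](C)[C@H](C)CO[Si](C)(C)C(C)(C)C)c1c(OS(=O)(=O)C(F)(F)F)cc(OC)c(OC)c1OC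
F4 | step 8 | 4-diazo-3,5-dioxocyclohexyl analogue of F3 | [N-]=[N+]=C1C(=O)CC(CC1=O)(C[C@@H](C)[C@H](C)CO[Si](C)(C)C(C)(C)C)c1c(OS(=O)(=O)C(F)(F)F)cc(OC)c(OC)c1OC
F5 | step 8 | 2-[1-[(2R,3S)-4-(tert-butyldimethylsilyloxy)-2,3-dimethylbutyl]-3,5-dihydroxy-4-oxocyclohexa-2,5-dien-1-yl]-3,4,5-trimethoxyphenyl trifluoromethanesulfonate (bis-enol of the trione) | OC1=CC(C=C(O)C1=O)(C[C@@H](C)[C@H](C)CO[Si](C)(C)C(C)(C)C)c1c(OS(=O)(=O)C(F)(F)F)cc(OC)c(OC)c1OC
F6 | step 9 | 2-[1-[(2R,3S)-4-hydroxy-2,3-dimethylbutyl]-3,5-dimethoxy-4-oxocyclohexa-2,5-dien-1-yl]-3,4,5-trimethoxyphenyl trifluoromethanesulfonate | COC1=CC(C=C(OC)C1=O)(C[C@@H](C)[C@H](C)CO)c1c(OS(=O)(=O)C(F)(F)F)cc(OC)c(OC)c1OC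
F7 | step 9 | 2-[1-[(2R,3S)-2,3-dimethyl-4-oxobutyl]-3,5-dimethoxy-4-oxocyclohexa-2,5-dien-1-yl]-3,4,5-trimethoxyphenyl trifluoromethanesulfonate | COC1=CC(C=C(OC)C1=O)(C[C@@H](C)[C@H](C)C=O)c1c(OS(=O)(=O)C(F)(F)F)cc(OC)c(OC)c1OC
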